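## Analysis of the target

Target 22 is a macrocyclic bis(bibenzyl). Four benzene rings are tied into one 19-membered ring by two CH2CH2 bridges and two diaryl ether oxygens, in the order ring A–O–ring B–CH2CH2–ring C–O–ring D–CH2CH2–ring A. Rings A and C carry the same pattern: the ethylene arm on C1, the ether oxygen on C3 and free hydroxyls on C4 and C5. Ring B is a 1,4-phenylene and ring D a 1,3-phenylene (arm on C1, ether oxygen on C3). There is no stereocenter and the molecule is achiral, so the only geometric question, the E/Z ratio of alkene intermediates, disappears on saturation. The sensitive groups are the two catechols, which oxidise to ortho-quinones in air and bind metals, so all four hydroxyls are best carried as methyl ethers to the last step. The difficulty lies in the two diaryl ethers, each on a trioxygenated ring next to another oxygen substituent, and in closing a large ring from a flexible chain. Ring B offers a handle, because its oxygen is para to its carbon arm, which can be a formyl group when that ether is made. Ring D does not, since C3 is meta to the arm and unactivated; but C4 of ring D (ortho to C3, para to C1) is a CH in 22, and the strategy rests on placing a nitro group there for the ring closure and erasing it afterwards.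

## Retrosynthetic reasoning

**22 to 21.** The four O–H groups are traced back to O–CH3. Starting materials 1 and 4 already carry these methyl ethers, so the protection costs no step. The forward reaction is one Lewis-acid ether cleavage that must remove four methyl groups and leave both aryl–O–aryl bonds, which offer no sp3 carbon for attack.

**21 to 19 to 18.** The hydrogen on C4 of ring D is traced back to an amino group (19) and that to a nitro group (18). This adds two forward steps (reduction, then diazotisation to 20 and hydrogen transfer) but gives ring D an activator exactly ortho to the ether carbon.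

**18 to 16 (through phenoxide 17).** The bond between the ring C oxygen and C3 of ring D is cut, which opens the macrocycle. This bond is chosen because it is the one that profits from the nitro group: the ring closure then needs only a weak base, with no copper and no carbanion. The other ether (ring A–O–ring B) can be made early and intermolecularly with the para formyl handle. Closing at an ethylene bridge instead would put ylide or low-valent metal chemistry next to a nitroarene. The forward reaction has to make one phenoxide find one C–F carbon within the same molecule.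

**16 to 15 to 14.** The ring C hydroxyl is masked as a benzyl ether, and both CH2–CH2 bridges are traced back to CH=CH. The mask is needed because a free phenoxide would attack the fluoronitroarene of another molecule as soon as ring D is attached. The forward steps must saturate two alkenes without touching the nitro group, the C–F bond or the O-benzyl group, and then remove benzyl without touching the methyl ethers.

**14 to 11 and 12.** The double bond between the ring A arm and ring D is cut by a Wittig disconnection. Aldehyde 12 is a catalogue compound that already has fluorine meta and nitro para to the carbon arm. As an electron-poor aldehyde it reacts quickly with the semi-stabilised ylide 13 under a weak base.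

**11 to 10 to 9.** The phosphonium group on the ring A arm is traced back through the benzylic alcohol to a methyl ester. The ester is inert in the first olefination and keeps the two carbonyl carbons of 3 distinct.

**9 to 3 and 7.** The double bond between ring B and ring C is cut by a second Wittig disconnection, with ylide 8 from salt 7 and the formyl group of 3.

**3 to 1 and 2.** The bond between the ring A oxygen and ring B is cut. The para formyl group of 2 activates the fluoride for displacement by the phenoxide of 1 and afterwards serves as the olefination handle, so no activator has to be removed.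

**7 to 6 to 5 to 4.** Salt 7 is traced back through the benzylic alcohol 6 and the benzyl-protected aldehyde 5 to the commercial hydroxy aldehyde 4.

## Alternatives that were turned down

**Alternative 1:** The ring C–O–ring D ether bond and the neighbouring C–O bond of the hydroxyl on ring C are cut together. This leads back to a 3-methoxyaryne, released from the iodo aryl sulfonate A2 by iodine–magnesium exchange, and to 3-bromophenol A3 as its magnesium salt. In the forward key step the phenoxide adds to the aryne carbon remote from the methoxy group, and the aryl magnesium formed next to the methoxy group is borylated and oxidised to give phenol A1.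
- For: two C–O bonds are placed on the crowded ring in one flask with regiochemistry fixed by the inductive effect of the methoxy group. Ring D enters as the nucleophile, so it needs no activator and no later removal; on that point this plan is stronger, saving the two nitro-removal steps.
- Against: the step closes no ring, so the macrocyclisation still has to be solved at another bond. The oxygenation pattern it builds can be bought ready-made (as in 1 and 4). Magnesium phenoxides are slow partners for arynes, and the aryl magnesium flanked by two oxygens is easily protonated, which would give the ether without the hydroxyl. A2 itself needs several steps.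
- Comparison: the chosen route buys the oxygen pattern and spends its one risky step on the ring closure itself.

**Alternative 2:** The two outer C5–O bonds of rings A and C are cut, leading back to the dideoxy macrocycle A5, a bis(monophenol). In the forward key step a pentavalent iodine oxidant oxygenates each phenol at its only unsubstituted ortho carbon to give the bis(ortho-quinone) A4, which a mild reductant would take to the bis(catechol).
- For: the outer oxygens need no protecting group, the regiochemistry is unambiguous because the other ortho position carries the aryloxy group, and the final boron-halide demethylation is avoided. On end-game economy this plan is stronger.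
- Against: the most delicate oxidation is done twice on the most advanced material. An ortho-quinone with an aryloxy group on the adjacent carbon is a vinylogous aryl ester, open to addition–elimination that would cut the macrocycle and to Diels–Alder dimerisation. The four benzylic CH2 groups are also oxidisable. A5 still has to be cyclised, without help from any activator.
- Comparison: the chosen route carries all oxygens as stable methyl ethers from commercial materials and pays one demethylation step for a ring closure under mild base.

**Alternative 3:** Ring D is cut across two C–C bonds, back to the 4-aryloxy-6-arylethyl-2-pyranone A7 (derived from triacetic acid lactone A9) and phenyl vinyl sulfone A8. In the forward key step a Diels–Alder addition across C3 and C6 of the pyranone is followed by loss of CO2 and benzenesulfinic acid, which leaves the new benzene ring D in aldehyde A6.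
- For: the meta relation of oxygen and carbon arm is written into the lactone, the orientation of the cycloaddition is irrelevant because both sulfone carbons end as CH, and the ether oxygen is attached while its carbon is still part of a vinylogous acid. On making the unactivated meta ether without copper it is as strong as the chosen route, and it needs no activator removal.
- Against: a benzene ring that is available from the shelf with the right substituents (12) is built atom by atom. Pyranone cycloadditions with aromatisation need high temperature, at which the free aldehyde must survive and A8 tends to polymerise. Alkylation of the lactone methyl group and O-arylation with a hindered phenol add steps. No ring of the macrocycle is closed.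
- Comparison: the chosen route uses ring D as purchased, and the same nitro group that makes the ether also closes the 19-membered ring.

Key step: step 11

Assumption: both Wittig olefinations give E/Z mixtures, which are carried on unseparated because step 9 saturates both double bonds.

## Route

Step 1
Reactants: 1 methyl 3-hydroxy-4,5-dimethoxybenzoate; 2 4-fluorobenzaldehyde
Product: 3 methyl 3-(4-formylphenoxy)-4,5-dimethoxybenzoate
Conditions: K2CO3, DMF, 130 °C
Reagents that add atoms: none
Why: Nucleophilic aromatic substitution (SNAr): the phenoxide of 1 adds para to the formyl group of 2, which stabilises the anionic σ-adduct, and fluoride leaves; the activating formyl group is the carbon that later becomes the bridge to ring C.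

Step 2
Reactants: 4 3-hydroxy-4,5-dimethoxybenzaldehyde
Product: 5 3-(benzyloxy)-4,5-dimethoxybenzaldehyde
Conditions: BnBr, K2CO3, DMF, 25 °C
Reagents that add atoms: benzyl bromide, BrCc1ccccc1
Why: Williamson ether synthesis; the benzyl ether masks the one hydroxyl that must stay silent until the ring closure and tolerates base, hydride and weak acid.

Step 3
Reactants: 5 3-(benzyloxy)-4,5-dimethoxybenzaldehyde
Product: 6 [3-(benzyloxy)-4,5-dimethoxyphenyl]methanol
Conditions: NaBH4, MeOH, 0 °C
Reagents that add atoms: none
Why: Borohydride reduction of an aryl aldehyde to the benzylic alcohol; nothing else in 5 is reducible.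

Step 4
Reactants: 6 [3-(benzyloxy)-4,5-dimethoxyphenyl]methanol
Product: 7 [3-(benzyloxy)-4,5-dimethoxybenzyl]triphenylphosphonium bromide
Conditions: PPh3·HBr, MeCN, reflux
Reagents that add atoms: triphenylphosphine hydrobromide, [Br-].c1ccc(cc1)[PH+](c1ccccc1)c1ccccc1
Why: Direct phosphonium salt formation from an electron-rich benzylic alcohol: protonation, ionisation assisted by the para methoxy group (SN1-like) and capture by PPh3; the aryl benzyl ether is stable to this weak acid.

Step 5
Reactants: 3 methyl 3-(4-formylphenoxy)-4,5-dimethoxybenzoate; 7 [3-(benzyloxy)-4,5-dimethoxybenzyl]triphenylphosphonium bromide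
Product: 9 methyl 3-{4-[2-(3-benzyloxy-4,5-dimethoxyphenyl)ethenyl]phenoxy}-4,5-dimethoxybenzoate (E/Z mixture), via ring C benzylidenephosphorane 8 (not isolated)
Conditions: K2CO3, 18-crown-6, CH2Cl2, reflux
Reagents that add atoms: none
Why: Wittig olefination under solid–liquid phase-transfer conditions; the semi-stabilised ylide 8 forms in low concentration and adds to the formyl group, the methyl ester is untouched, and the alkene geometry is irrelevant because step 9 saturates it.

Step 6
Reactants: 9 methyl 3-{4-[2-(3-benzyloxy-4,5-dimethoxyphenyl)ethenyl]phenoxy}-4,5-dimethoxybenzoate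
Product: 10 (3-{4-[2-(3-benzyloxy-4,5-dimethoxyphenyl)ethenyl]phenoxy}-4,5-dimethoxyphenyl)methanol (E/Z mixture)
Conditions: LiAlH4, THF, 0 °C
Reagents that add atoms: none
Why: Hydride reduction of the benzoate to the benzylic alcohol; the unactivated stilbene, the benzyl ether and the diaryl ether do not react with LiAlH4 at 0 °C.

Step 7
Reactants: 10 (3-{4-[2-(3-benzyloxy-4,5-dimethoxyphenyl)ethenyl]phenoxy}-4,5-dimethoxyphenyl)methanol
Product: 11 (3-{4-[2-(3-benzyloxy-4,5-dimethoxyphenyl)ethenyl]phenoxy}-4,5-dimethoxybenzyl)triphenylphosphonium bromide (E/Z mixture)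
Conditions: PPh3·HBr, MeCN, 60 °C
Reagents that add atoms: triphenylphosphine hydrobromide, [Br-].c1ccc(cc1)[PH+](c1ccccc1)c1ccccc1
Why: Same SN1-type phosphonium salt formation as in step 4; the ring A carbinol has a para methoxy group (C4) and ionises readily, and the moderate temperature should limit acid-mediated change at the stilbene to harmless E/Z isomerisation.

Step 8
Reactants: 11 (3-{4-[2-(3-benzyloxy-4,5-dimethoxyphenyl)ethenyl]phenoxy}-4,5-dimethoxybenzyl)triphenylphosphonium bromide; 12 3-fluoro-4-nitrobenzaldehyde
Product: 14 4-[2-(3-{4-[2-(3-benzyloxy-4,5-dimethoxyphenyl)ethenyl]phenoxy}-4,5-dimethoxyphenyl)ethenyl]-2-fluoro-1-nitrobenzene (mixture of alkene isomers), via ring A benzylidenephosphorane 13 (not isolated)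
Conditions: K2CO3, 18-crown-6, CH2Cl2, 25 °C
Reagents that add atoms: none
Why: Wittig olefination; the electron-poor aldehyde 12 is a fast acceptor for ylide 13, and the weak, poorly nucleophilic base in CH2Cl2 should leave the fluoride ortho to the nitro group in place.

Step 9
Reactants: 14 4-[2-(3-{4-[2-(3-benzyloxy-4,5-dimethoxyphenyl)ethenyl]phenoxy}-4,5-dimethoxyphenyl)ethenyl]-2-fluoro-1-nitrobenzene
Product: 15 4-[2-(3-{4-[2-(3-benzyloxy-4,5-dimethoxyphenyl)ethyl]phenoxy}-4,5-dimethoxyphenyl)ethyl]-2-fluoro-1-nitrobenzene
Conditions: KO2CN=NCO2K (excess, in portions), AcOH, MeOH/1,4-dioxane, 25 to 40 °C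
Reagents that add atoms: none
Why: Diimide reduction (concerted syn transfer of two hydrogens to each C=C); acetic acid releases diimide from the azodicarboxylate with only N2, CO2 and KOAc as by-products, so no N- or S-nucleophile that could displace the activated fluoride is present, and nitro, C–F and O-benzyl groups are inert to diimide.

Step 10
Reactants: 15 4-[2-(3-{4-[2-(3-benzyloxy-4,5-dimethoxyphenyl)ethyl]phenoxy}-4,5-dimethoxyphenyl)ethyl]-2-fluoro-1-nitrobenzene
Product: 16 5-[2-(4-{5-[2-(3-fluoro-4-nitrophenyl)ethyl]-2,3-dimethoxyphenoxy}phenyl)ethyl]-2,3-dimethoxyphenol (seco phenol)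
Conditions: BCl3, C6HMe5, CH2Cl2, −78 °C
Reagents that add atoms: none
Why: Lewis-acid debenzylation with a cation scavenger: BCl3 coordinates the benzylic ether oxygen and the benzyl cation is transferred to pentamethylbenzene; at −78 °C the aryl methyl ethers, the nitro group and the C–F bond should not be attacked.

Step 11
Reactants: 16 5-[2-(4-{5-[2-(3-fluoro-4-nitrophenyl)ethyl]-2,3-dimethoxyphenoxy}phenyl)ethyl]-2,3-dimethoxyphenol
Product: 18 tetra-O-methyl nitro macrocycle (19-membered ring A–O–B–CH2CH2–C–O–D–CH2CH2–A, methoxy groups on C4 and C5 of rings A and C, nitro group on C4 of ring D), via potassium phenoxide 17 (not isolated)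
Conditions: K2CO3, DMF, 2 mM (slow addition of 16), 25 to 50 °C
Reagents that add atoms: none
Why: K2CO3 deprotonates the only free hydroxyl (C3 of ring C) to give phenoxide 17, whose oxygen adds to the fluorine-bearing C3 of ring D; the charge of the anionic σ-adduct is delocalised into the nitro group on C4, and loss of fluoride restores the arene (addition–elimination, SNAr). The closest known reaction type is the macrocyclic etherification of phenoxides on ortho-fluoronitroarenes, with later reductive removal of the nitro group. The 19-membered ring closes by attack of the chain-end oxygen on an sp2 carbon whose activated C=C(NO2) bond lies outside the new ring, formally a 19-exo-trig addition followed by expulsion of fluoride; a ring of this size has no strain or trajectory problem, but nothing preorganises the chain. No stereocenter is formed. Ring closure must win over chain growth, which slow addition into a 2 mM solution should secure because cyclisation is first order and oligomerisation second order. Attack must occur only at the C–F carbon, which the substrate secures: it has one phenol and one carbon that carries both a leaving group and ortho nitro activation, while the methoxy- and aryloxy-bearing carbons of rings A to C are unactivated. The CH2 group para to the nitro group is weakly acidic, and the choice of K2CO3, strong enough for the phenol only, should keep it untouched.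

Step 12
Reactants: 18 tetra-O-methyl nitro macrocycle
Product: 19 tetra-O-methyl amino macrocycle (NH2 on C4 of ring D)
Conditions: Fe, NH4Cl, EtOH/H2O, 80 °C
Reagents that add atoms: none
Why: Béchamp-type reduction of the nitroarene by zerovalent iron in a buffered protic medium; aryl ethers and bibenzyl bridges are unaffected.

Step 13
Reactants: 19 tetra-O-methyl amino macrocycle
Product: 21 tetra-O-methyl macrocycle (ring D unsubstituted at C4), via diazonium chloride 20 (not isolated)
Conditions: NaNO2, HCl, THF/H2O, 0 °C; then H3PO2 (50% aq., excess), 0 to 25 °C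
Reagents that add atoms: none
Why: Diazotisation followed by hydrodediazoniation: diazonium ion 20 is reduced by hypophosphorous acid in a radical chain in which the aryl radical takes hydrogen from a P–H bond, so N2 is lost and hydrogen is left on C4 of ring D; the large excess of H3PO2 should let hydrogen transfer outrun attack of the radical on the neighbouring ring C.

Step 14
Reactants: 21 tetra-O-methyl macrocycle
Product: 22 target CNP0511668.0 (hydroxyls on C4 and C5 of rings A and C)
Conditions: BBr3, CH2Cl2, −78 to 25 °C; degassed MeOH/H2O work-up under argon
Reagents that add atoms: none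
Why: Lewis-acid demethylation: BBr3 coordinates each methoxy oxygen and bromide removes the methyl group by SN2; the diaryl ether C–O bonds offer no sp3 carbon and survive, and the oxygen-free work-up protects the two catechols.

## Compound list

1 | methyl 3-hydroxy-4,5-dimethoxybenzoate | COC(=O)c1cc(O)c(OC)c(OC)c1 | starting material
2 | 4-fluorobenzaldehyde | O=Cc1ccc(F)cc1 | starting material
3 | methyl 3-(4-formylphenoxy)-4,5-dimethoxybenzoate | COC(=O)c1cc(OC)c(OC)c(Oc2ccc(C=O)cc2)c1 | intermediate
4 | 3-hydroxy-4,5-dimethoxybenzaldehyde | COc1cc(C=O)cc(O)c1OC | starting material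
5 | 3-(benzyloxy)-4,5-dimethoxybenzaldehyde | COc1cc(C=O)cc(OCc2ccccc2)c1OC | intermediate
6 | [3-(benzyloxy)-4,5-dimethoxyphenyl]methanol | COc1cc(CO)cc(OCc2ccccc2)c1OC | intermediate
7 | [3-(benzyloxy)-4,5-dimethoxybenzyl]triphenylphosphonium bromide | [Br-].COc1cc(C[P+](c2ccccc2)(c2ccccc2)c2ccccc2)cc(OCc2ccccc2)c1OC | intermediate
8 | ring C benzylidenephosphorane (ylide of 7), not isolated | COc1cc(C=P(c2ccccc2)(c2ccccc2)c2ccccc2)cc(OCc2ccccc2)c1OC | intermediate
9 | methyl 3-{4-[2-(3-benzyloxy-4,5-dimethoxyphenyl)ethenyl]phenoxy}-4,5-dimethoxybenzoate (E/Z mixture, geometry not defined) | COC(=O)c1cc(OC)c(OC)c(Oc2ccc(C=Cc3cc(OC)c(OC)c(OCc4ccccc4)c3)cc2)c1 | intermediate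
10 | (3-{4-[2-(3-benzyloxy-4,5-dimethoxyphenyl)ethenyl]phenoxy}-4,5-dimethoxyphenyl)methanol (E/Z mixture) | OCc1cc(OC)c(OC)c(Oc2ccc(C=Cc3cc(OC)c(OC)c(OCc4ccccc4)c3)cc2)c1 | intermediate
11 | (3-{4-[2-(3-benzyloxy-4,5-dimethoxyphenyl)ethenyl]phenoxy}-4,5-dimethoxybenzyl)triphenylphosphonium bromide (E/Z mixture) | [Br-].COc1cc(C[P+](c2ccccc2)(c2ccccc2)c2ccccc2)cc(Oc2ccc(C=Cc3cc(OC)c(OC)c(OCc4ccccc4)c3)cc2)c1OC | intermediate
12 | 3-fluoro-4-nitrobenzaldehyde | O=Cc1ccc([N+](=O)[O-])c(F)c1 | starting material
13 | ring A benzylidenephosphorane (ylide of 11), not isolated | COc1cc(C=P(c2ccccc2)(c2ccccc2)c2ccccc2)cc(Oc2ccc(C=Cc3cc(OC)c(OC)c(OCc4ccccc4)c3)cc2)c1OC | intermediate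
14 | 4-[2-(3-{4-[2-(3-benzyloxy-4,5-dimethoxyphenyl)ethenyl]phenoxy}-4,5-dimethoxyphenyl)ethenyl]-2-fluoro-1-nitrobenzene (mixture of alkene isomers) | COc1cc(C=Cc2ccc([N+](=O)[O-])c(F)c2)cc(Oc2ccc(C=Cc3cc(OC)c(OC)c(OCc4ccccc4)c3)cc2)c1OC | intermediate
15 | 4-[2-(3-{4-[2-(3-benzyloxy-4,5-dimethoxyphenyl)ethyl]phenoxy}-4,5-dimethoxyphenyl)ethyl]-2-fluoro-1-nitrobenzene | COc1cc(CCc2ccc([N+](=O)[O-])c(F)c2)cc(Oc2ccc(CCc3cc(OC)c(OC)c(OCc4ccccc4)c3)cc2)c1OC | intermediate
16 | 5-[2-(4-{5-[2-(3-fluoro-4-nitrophenyl)ethyl]-2,3-dimethoxyphenoxy}phenyl)ethyl]-2,3-dimethoxyphenol | COc1cc(CCc2ccc(cc2)Oc2cc(CCc3ccc([N+](=O)[O-])c(F)c3)cc(OC)c2OC)cc(O)c1OC | intermediate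
17 | potassium phenoxide of 16, not isolated | [K+].COc1cc(CCc2ccc(cc2)Oc2cc(CCc3ccc([N+](=O)[O-])c(F)c3)cc(OC)c2OC)cc([O-])c1OC | intermediate
18 | tetra-O-methyl nitro macrocycle (nitro on C4 of ring D) | COc1cc2cc(c1OC)Oc1ccc(cc1)CCc1cc(OC)c(OC)c(c1)Oc1cc(ccc1[N+](=O)[O-])CC2 | intermediate
19 | tetra-O-methyl amino macrocycle (NH2 on C4 of ring D) | COc1cc2cc(c1OC)Oc1ccc(cc1)CCc1cc(OC)c(OC)c(c1)Oc1cc(ccc1N)CC2 | intermediate
20 | diazonium chloride of 19, not isolated | [Cl-].COc1cc2cc(c1OC)Oc1ccc(cc1)CCc1cc(OC)c(OC)c(c1)Oc1cc(ccc1[N+]#N)CC2 | intermediate
21 | tetra-O-methyl macrocycle | COc1cc2cc(c1OC)Oc1ccc(cc1)CCc1cc(OC)c(OC)c(c1)Oc1cccc(c1)CC2 | intermediate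
22 | CNP0511668.0 | Oc1cc2cc(c1O)Oc1ccc(cc1)CCc1cc(O)c(O)c(c1)Oc1cccc(c1)CC2 | target

## Step count and least certain steps

Total step count: 14. Longest linear sequence: 13 steps (from 4 through steps 2 to 14).

**Step 11 (key step).** The most likely failure is chain growth: phenoxide 17 attacks the fluoronitroarene of another molecule because the two ethylene bridges leave the seco chain without any bias towards the folded form. If the closure is forced thermally, deprotonation of the CH2 group para to the nitro group opens degradation paths.
Fallback: the same ether bond is closed by copper catalysis on a nitro-free ring D, which also removes the two steps that erase the nitro group. It sets out from 11, which is olefinated with 3-bromobenzaldehyde F1 (K2CO3, 18-crown-6, CH2Cl2) to the bromo diene F2. Diimide reduction (TsNHNH2, NaOAc, DME/H2O, reflux, unproblematic without the fluoronitroarene) should give the saturated bromide F3, and BCl3 with pentamethylbenzene the seco bromophenol F4. An intramolecular Ullmann etherification of F4 (CuI, N,N-dimethylglycine, Cs2CO3, 1,4-dioxane, 100 °C, high dilution) comes back to the route at 21.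

**Step 9.** Hydrogen transfer may stay incomplete, because diimide disproportionates faster than it adds to two aryl-conjugated double bonds; partly reduced mixtures would result.
Fallback: the two alkenes are reduced at different stages and by different methods. It sets out from 9, which is saturated with TsNHNH2 and NaOAc to the saturated ester F5 while no sensitive ring is present. LiAlH4 gives the saturated alcohol F6, PPh3·HBr the saturated phosphonium bromide F7, and Wittig reaction with 12 the mono-alkene F8. The single nitrostilbene double bond of F8 is then hydrogenated homogeneously (H2, RhCl(PPh3)3, benzene/EtOH), which leaves nitro, C–F and O-benzyl groups alone, and the route is rejoined at 15.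

**Step 8.** Aldehyde 12 may be consumed by the basic medium before olefination, through displacement of its activated fluoride by hydroxide traces or by the ylide carbon.
Fallback: the polarity of the olefination is reversed. It sets out from 10, which MnO2 in CH2Cl2 oxidises to the ring A aldehyde F9. Commercial 4-(bromomethyl)-2-fluoro-1-nitrobenzene F10 is quaternised with PPh3 in toluene to (3-fluoro-4-nitrobenzyl)triphenylphosphonium bromide F11. Its ylide is stabilised by the para nitro group, forms with K2CO3 at room temperature and is a poor SNAr nucleophile. Wittig reaction of F9 with F11 comes back to the route at 14.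

**Step 13.** The diazonium ion may be diverted from hydrogen transfer: triazene formation with unreacted, poorly soluble amine, capture by water, or attack of the aryl radical on the adjacent ring C (a Pschorr-type closure, possible because the radical sits ortho to the diaryl ether).
Fallback: the nitro group is removed directly, without amine or diazonium ion. It sets out from 18, which is subjected to palladium-catalysed reductive denitration (Pd(acac)2, BrettPhos, K3PO4, propan-2-ol, 1,4-dioxane, 130 °C). Zerovalent palladium inserts into the aryl–NO2 bond, the alkoxide supplies hydride, and the route is rejoined at 21. No new compound is made.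

**Step 7.** The acid may damage the electron-rich stilbene (HBr addition, cationic oligomerisation) while the benzylic alcohol ionises.
Fallback: the alcohol is activated under neutral conditions and quaternised separately. It sets out from 10, which CBr4 and PPh3 in CH2Cl2 at 0 °C convert to the benzylic bromide F12. Heating F12 with PPh3 in toluene comes back to the route at 11.

## Further compounds

F1 | step 11 | 3-bromobenzaldehyde | O=Cc1cccc(Br)c1
F2 | step 11 | 1-bromo-3-[2-(3-{4-[2-(3-benzyloxy-4,5-dimethoxyphenyl)ethenyl]phenoxy}-4,5-dimethoxyphenyl)ethenyl]benzene (mixture of alkene isomers) | COc1cc(C=Cc2cccc(Br)c2)cc(Oc2ccc(C=Cc3cc(OC)c(OC)c(OCc4ccccc4)c3)cc2)c1OC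
F3 | step 11 | 1-bromo-3-[2-(3-{4-[2-(3-benzyloxy-4,5-dimethoxyphenyl)ethyl]phenoxy}-4,5-dimethoxyphenyl)ethyl]benzene | COc1cc(CCc2cccc(Br)c2)cc(Oc2ccc(CCc3cc(OC)c(OC)c(OCc4ccccc4)c3)cc2)c1OC
F4 | step 11 | 5-[2-(4-{5-[2-(3-bromophenyl)ethyl]-2,3-dimethoxyphenoxy}phenyl)ethyl]-2,3-dimethoxyphenol | COc1cc(CCc2ccc(cc2)Oc2cc(CCc3cccc(Br)c3)cc(OC)c2OC)cc(O)c1OC
F5 | step 9 | methyl 3-{4-[2-(3-benzyloxy-4,5-dimethoxyphenyl)ethyl]phenoxy}-4,5-dimethoxybenzoate | COC(=O)c1cc(OC)c(OC)c(Oc2ccc(CCc3cc(OC)c(OC)c(OCc4ccccc4)c3)cc2)c1
F6 | step 9 | (3-{4-[2-(3-benzyloxy-4,5-dimethoxyphenyl)ethyl]phenoxy}-4,5-dimethoxyphenyl)methanol | OCc1cc(OC)c(OC)c(Oc2ccc(CCc3cc(OC)c(OC)c(OCc4ccccc4)c3)cc2)c1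
F7 | step 9 | (3-{4-[2-(3-benzyloxy-4,5-dimethoxyphenyl)ethyl]phenoxy}-4,5-dimethoxybenzyl)triphenylphosphonium bromide | [Br-].COc1cc(C[P+](c2ccccc2)(c2ccccc2)c2ccccc2)cc(Oc2ccc(CCc3cc(OC)c(OC)c(OCc4ccccc4)c3)cc2)c1OC
F8 | step 9 | 4-[2-(3-{4-[2-(3-benzyloxy-4,5-dimethoxyphenyl)ethyl]phenoxy}-4,5-dimethoxyphenyl)ethenyl]-2-fluoro-1-nitrobenzene (E/Z mixture) | COc1cc(C=Cc2ccc([N+](=O)[O-])c(F)c2)cc(Oc2ccc(CCc3cc(OC)c(OC)c(OCc4ccccc4)c3)cc2)c1OC
F9 | step 8 | 3-{4-[2-(3-benzyloxy-4,5-dimethoxyphenyl)ethenyl]phenoxy}-4,5-dimethoxybenzaldehyde (E/Z mixture) | O=Cc1cc(OC)c(OC)c(Oc2ccc(C=Cc3cc(OC)c(OC)c(OCc4ccccc4)c3)cc2)c1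
F10 | step 8 | 4-(bromomethyl)-2-fluoro-1-nitrobenzene | [O-][N+](=O)c1ccc(CBr)cc1F
F11 | step 8 | (3-fluoro-4-nitrobenzyl)triphenylphosphonium bromide | [Br-].[O-][N+](=O)c1ccc(C[P+](c2ccccc2)(c2ccccc2)c2ccccc2)cc1F
F0 | step 13 | none | none
F12 | step 7 | 1-(bromomethyl)-3-{4-[2-(3-benzyloxy-4,5-dimethoxyphenyl)ethenyl]phenoxy}-4,5-dimethoxybenzene (E/Z mixture) | BrCc1cc(OC)c(OC)c(Oc2ccc(C=Cc3cc(OC)c(OC)c(OCc4ccccc4)c3)cc2)c1
A1 | alternative 1 | 2-(3-bromophenoxy)-4-(1,3-dioxolan-2-yl)-6-methoxyphenol | COc1cc(cc(Oc2cccc(Br)c2)c1O)C1OCCO1
A2 | alternative 1 | 5-(1,3-dioxolan-2-yl)-2-iodo-3-methoxyphenyl 4-chlorobenzenesulfonate | COc1cc(cc(OS(=O)(=O)c2ccc(Cl)cc2)c1I)C1OCCO1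
A3 | alternative 1 | 3-bromophenol | Oc1cccc(Br)c1
A4 | alternative 2 | macrocyclic bis(ortho-quinone) | O=C1C=C2C=C(C1=O)Oc1ccc(cc1)CCC1=CC(=O)C(=O)C(=C1)Oc1cccc(c1)CC2
A5 | alternative 2 | dideoxy macrocycle (one hydroxyl on C4 of ring A and of ring C) | Oc1ccc2cc1Oc1ccc(cc1)CCc1ccc(O)c(c1)Oc1cccc(c1)CC2
A6 | alternative 3 | 3-[3-[2-(3-benzyloxy-4,5-dimethoxyphenyl)ethyl]phenoxy]-4,5-dimethoxybenzaldehyde | O=Cc1cc(OC)c(OC)c(c1)Oc1cccc(c1)CCc1cc(OC)c(OC)c(OCc2ccccc2)c1
A7 | alternative 3 | 4-(5-formyl-2,3-dimethoxyphenoxy)-6-[2-(3-benzyloxy-4,5-dimethoxyphenyl)ethyl]-2H-pyran-2-one | O=Cc1cc(OC)c(OC)c(c1)OC1=CC(=O)OC(CCc2cc(OC)c(OC)c(OCc3ccccc3)c2)=C1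
A8 | alternative 3 | phenyl vinyl sulfone | C=CS(=O)(=O)c1ccccc1
A9 | alternative 3 | triacetic acid lactone (4-hydroxy-6-methyl-2H-pyran-2-one) | CC1=CC(O)=CC(=O)O1
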